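## Structural features

The target is a linear tridepside: three tetrasubstituted benzene rings joined by two aryl ester bonds, from the C1 carbonyl of ring A to the C4 oxygen of ring B and from the C1 carbonyl of ring B to the C4 oxygen of ring C, which ends in a methyl ester at its C1. Each ring carries the carbonyl at C1, a methyl group at C6 and oxygen at C2 and C4: free hydroxyls at C2 and C4 of ring A, a methyl ether at C2 of ring B, a free hydroxyl at C2 of ring C. There is no stereocenter and no ring other than the three arenes, so nothing stereochemical has to be set or preserved. The fragile groups are the two aryl esters, which are open to hydrolysis, transesterification and acyl migration under basic or nucleophilic conditions, and the electron-rich phenols; benzoic acids with two ortho donors also lose carbon dioxide easily. The difficulty lies in the oxygen pattern and not in the skeleton: on rings A and C two oxygens of similar reactivity must end up differently, and any ester formed on a fully oxygenated ring has to be made at a carbonyl flanked by two ortho substituents. The key step uses the fact that C2–H of ring A and C2–H of ring C are each the only open position ortho to an ester carbonyl, because C6 is methylated, while the ring B carbonyl sits between OMe at C2 and methyl at C6 and has no ortho hydrogen. Both chelated hydroxyls can therefore be introduced last, directed by the esters themselves.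

## Logic of the disconnections

18 ⇒ 15 (through 17 and 16). The two aryl C2–O bonds of rings A and C are cut. These hydroxyls are what make a conventional assembly awkward: they impose a C2/C4 distinction on two rings and turn the ring A acid into a di-ortho-substituted one. Without them rings A and C are monophenolic and both come from 1. The forward step must oxygenate two C–H bonds, each ortho to an ester, in a molecule holding two aryl esters. The ring A C4 oxygen is deliberately not carried into this step as a benzyl ether, since such an ether would be exposed to acidolysis, benzylic oxidation and re-benzylation of the donor-substituted rings in a hot, acidic, oxidising medium. It enters as the free phenol of 15, is masked in the flask as the trifluoroacetate 16, and is released with the two new oxygens when 17 is hydrolysed, so no deprotection follows the key step.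

15 ⇒ 14. The O–CH2Ph bond at ring A C4 is cut. The benzyl group is needed only to keep the ring A phenol silent during the preceding esterification, and neutral hydrogenolysis is the mildest way to expose a phenol next to depside esters. The forward step needs only that nothing else is reducible, which holds.

14 ⇒ 12 + 10 (through 13). The acyl C–O bond of the A–B ester is cut, which makes the route convergent. Because 12 has only one ortho substituent, ordinary acid chloride chemistry is enough. The forward step must acylate the phenol of 10 without exchanging its existing hindered ester.

12 ⇒ 1 + 4 (through 11). The phenolic O–CH2Ph bond is cut; the carboxyl group is benzylated along with the phenol and freed again in the same flask. The only demand is that the benzyl ester, not the benzyl ether, is cleaved by hydroxide.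

10 ⇒ 9. The O–CH2Ph bond at ring B C4 is cut. This exposes the nucleophile for the A–B esterification only after the B–C ester is in place.

9 ⇒ 7 + 2 (through 8). The acyl C–O bond of the B–C ester is cut. The acid 7 is di-ortho-substituted and electron-rich, so the forward step should use acylium-type activation, and the phenol of 2, which has no second hydroxyl, can react only at the intended oxygen.

7 ⇒ 6 ⇒ 5 ⇒ 3 + 4. The ester O–CH3 bond, the ether O–CH3 bond at C2 and the O–CH2Ph bond at C4 are cut in turn. Ring B is the one ring whose two oxygens really differ, and the hydrogen bond of the C2 hydroxyl of 3 to its ester fixes the order: benzylation at C4 first, methylation at C2 second. The final ester cleavage must overcome the shielding of a di-ortho-substituted carbonyl.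

2 ⇒ 1. The ester O–CH3 bond is cut; one purchased acid thus supplies both ring C and ring A.

## Other disconnections considered

Alternative 1: The cut runs through ring C at C1–C6 and C3–C4, so that ring C is assembled from methyl acetoacetate A1 and methyl (E)-but-2-enoate A2.
- Forward key step: an alkoxide base adds the doubly activated carbon of A1 to the β-carbon of A2 (C1–C6). The enolate of the acetyl methyl group then closes onto the ester carbon that came from A2 (C3–C4, Dieckmann), giving the racemic trans dione A3. Its C4 enol oxygen would be acylated by 7 to the enol ester A4, the chain completed on the non-aromatic ring, and ring C dehydrogenated at the end.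
- In its favour: the feedstock is cheap and the ring formation is of a long-established type. The C2 carbonyl and the C4 vinylogous acid of A3 differ chemically, so C4 could be acylated without protecting C2.
- Equal or better: on telling the two ring C oxygens apart it is the equal of the chosen plan, which never has to do so either. It is the better plan in resting only on established reaction types.
- Against it here: ring C can be bought fully aromatic and fully oxygenated as 3, so building it gains nothing. A4 is a vinylogous anhydride and would be expected to hand its acyl group to any free phenol or amine it meets. Its enol double bond would not survive the hydrogenolyses that the benzyl protection of rings A and B relies on. The last step would have to oxidise ring C next to the electron-rich resorcinol of ring A.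
- Comparison: structurally it addresses ring C only, and the ring A C2 hydroxyl would still have to arrive on a doubly protected, di-ortho-substituted acid. Mechanistically it is polar and predictable where the chosen plan depends on a directed metalation with competing chelates. In step economy it is estimated two to three steps longer than the ten of the chosen plan, and the two stereocenters of A3 are made only to be destroyed.

Alternative 2: The cut removes both carbon substituents of ring B together, at C1–C(carbonyl) and C6–C(methyl).
- Forward key step: an alkyllithium exchanges the iodine of 2-iodo-3-methoxy-5-(triisopropylsilyloxy)phenyl trifluoromethanesulfonate A5 and the neighbouring triflate leaves. The aryne across C1–C6 is trapped by 1,1-dimethoxyethene A6 in a stepwise [2+2] addition that closes the four-membered ring of acetal A7. Hydrolysis to ketone A8 and attack of an oxygen nucleophile at its carbonyl would break the C(=O)–CH2 bond, leaving a carboxyl derivative at C1 and a methyl group at C6.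
- In its favour: the C2 methoxy group polarises the aryne so that the nucleophilic CH2 terminus of A6 should bond at C6 and the acetal carbon at C1, so the regiochemistry is built in.
- Equal or better: if A8 were opened directly by the phenoxide of 2, ring strain would drive formation of the hindered B–C ester with no carboxyl activation, which would be better than step 5 of the chosen plan.
- Against it here: A5 is a phloroglucinol derivative with three differently substituted oxygens and an iodine between two of them, so the oxygen-differentiation problem is only moved and costs several steps. Cryogenic organolithium chemistry is needed. The opening of A8 could break either C–C bond at the carbonyl. The end point is equivalent to 7, which the chosen plan reaches in three ordinary steps from 3.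
- Comparison: structurally it rebuilds a ring that is not the problem and leaves the C2 hydroxyls of rings A and C untouched. Mechanistically its key step is a known type with reliable polarity control, a lower risk than the chosen key step. In step economy it is estimated three to four steps longer.

Alternative 3: The cut opens ring B at C5–C6 and C3–C4, tracing C6, C1, C2 and C3 to a 2-pyrone and C4 and C5 to a ketene acetal.
- Forward key step: the pyrone ester of ring C, 3-(benzyloxy)-4-(methoxycarbonyl)-5-methylphenyl 4-methoxy-6-methyl-2-oxo-2H-pyran-5-carboxylate A9, is heated with 1,1-bis(trimethylsilyloxy)ethene A10. Cycloaddition with inverse electron demand across the pyrone diene, loss of the lactone bridge and of one silyloxy group, and desilylation on work-up would give the B–C depside phenol A11.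
- In its favour: the regiochemistry follows from polarisation, the CH2 terminus of A10 bonding to the pyrone carbon β to the ester, which becomes C6.
- Equal or better: ring B is formed with its C4 hydroxyl free and correctly placed, so A11 is ready for the A–B esterification with no protecting-group step on ring B. That is better than the chosen plan, which spends a benzylation and a hydrogenolysis on that oxygen.
- Against it here: the methoxy group is a donor on the diene and should slow an inverse-demand addition, and the methyl group sits on the very carbon that must be attacked. Long heating with a nucleophilic ketene acetal endangers the aryl ester. The pyrone acid needs its own synthesis. The ring C phenol needed for A9 has its C2 oxygen benzylated and its C4 oxygen free, the less accessible arrangement, so the differentiation the chosen plan avoids on ring C returns. Ring A must still come in as a doubly protected, di-ortho-substituted acid.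
- Comparison: structurally it solves ring B elegantly but not the hydroxyl problem of rings A and C. Mechanistically it is a pericyclic reaction of known type, against a chosen key step without direct precedent. In step economy it is estimated at eleven to twelve steps, comparable or slightly longer.

Key step: step 10

Remark on the chemistry: it is assumed that a phenol dissolved in TFA containing excess TFAA exists as its aryl trifluoroacetate, inert to the trivalent iodine oxidant and cleaved by water on work-up. This lets the ring A C4 oxygen enter step 10 without a separate protecting group. No compound of the route has a stereocenter.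

## Route

Step 1
Reactants: 1 4-hydroxy-2-methylbenzoic acid
Product: 2 methyl 4-hydroxy-2-methylbenzoate
Conditions: MeOH, H2SO4 (cat.), reflux
Reagents that add atoms: methanol, CO
Why: Fischer esterification; a benzoic acid with a single ortho methyl group still esterifies in excess methanol under acid catalysis, and the phenol is inert.

Step 2
Reactants: 3 methyl orsellinate (methyl 2,4-dihydroxy-6-methylbenzoate); 4 benzyl bromide
Product: 5 methyl 4-(benzyloxy)-2-hydroxy-6-methylbenzoate
Conditions: 4 (1.05 equiv), K2CO3, acetone, reflux
Reagents that add atoms: none
Why: Williamson etherification; the C2 hydroxyl is held in a hydrogen bond to the ester carbonyl and is less acidic and less nucleophilic, so one equivalent of halide with a weak base should alkylate the C4 oxygen only.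

Step 3
Reactants: 5 methyl 4-(benzyloxy)-2-hydroxy-6-methylbenzoate
Product: 6 methyl 4-(benzyloxy)-2-methoxy-6-methylbenzoate
Conditions: MeI (excess), K2CO3, DMF, 50 °C
Reagents that add atoms: iodomethane, CI
Why: Williamson O-methylation of the chelated phenol, which needs the dipolar solvent and excess MeI; no other acidic site remains.

Step 4
Reactants: 6 methyl 4-(benzyloxy)-2-methoxy-6-methylbenzoate
Product: 7 4-(benzyloxy)-2-methoxy-6-methylbenzoic acid
Conditions: KOH, DMSO/H2O, 90 °C; then HCl (aq), 0 °C
Reagents that add atoms: potassium hydroxide, [K+].[OH-]
Why: Saponification of a di-ortho-substituted benzoate; poorly solvated hydroxide in aqueous DMSO should reach the shielded carbonyl, and cold acidification avoids protodecarboxylation of the electron-rich acid.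

Step 5
Reactants: 7 4-(benzyloxy)-2-methoxy-6-methylbenzoic acid; 2 methyl 4-hydroxy-2-methylbenzoate
Product: 9 methyl 4-{[4-(benzyloxy)-2-methoxy-6-methylbenzoyl]oxy}-2-methylbenzoate, via mixed anhydride 8 (not isolated)
Conditions: TFAA (2 equiv), toluene, 0 °C → rt
Reagents that add atoms: trifluoroacetic anhydride, O=C(OC(=O)C(F)(F)F)C(F)(F)F (trifluoroacetyl group of 8 only; none of it remains in 9)
Why: TFAA-mediated depside esterification; the mixed anhydride 8 of the electron-rich, di-ortho-substituted acid ionises readily towards an acylium ion, which the only hydroxyl of 2 captures on oxygen, and benzyl ether and methyl ester are inert at room temperature.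

Step 6
Reactants: 9 methyl 4-{[4-(benzyloxy)-2-methoxy-6-methylbenzoyl]oxy}-2-methylbenzoate
Product: 10 methyl 4-[(4-hydroxy-2-methoxy-6-methylbenzoyl)oxy]-2-methylbenzoate
Conditions: H2 (1 atm), 10% Pd/C, EtOAc, rt
Reagents that add atoms: none
Why: Catalytic hydrogenolysis of the benzyl aryl ether under neutral conditions; the aryl ester, the methyl ester and the methyl ether are not reduced.

Step 7
Reactants: 1 4-hydroxy-2-methylbenzoic acid; 4 benzyl bromide
Product: 12 4-(benzyloxy)-2-methylbenzoic acid, via benzyl ester 11 (not isolated)
Conditions: 4 (2.3 equiv), K2CO3, DMF, 60 °C; then NaOH, MeOH/H2O, 60 °C; then HCl (aq)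
Reagents that add atoms: sodium hydroxide, [Na+].[OH-]
Why: Double Williamson benzylation of phenoxide and carboxylate, then saponification of the benzyl ester in the same flask; the benzyl aryl ether is stable to hydroxide.

Step 8
Reactants: 12 4-(benzyloxy)-2-methylbenzoic acid; 10 methyl 4-[(4-hydroxy-2-methoxy-6-methylbenzoyl)oxy]-2-methylbenzoate
Product: 14 methyl 4-[(4-{[4-(benzyloxy)-2-methylbenzoyl]oxy}-2-methoxy-6-methylbenzoyl)oxy]-2-methylbenzoate, via acid chloride 13 (not isolated)
Conditions: (COCl)2, DMF (cat.), CH2Cl2, 0 °C → rt, concentrate; then 10, Et3N, DMAP (cat.), CH2Cl2, 0 °C → rt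
Reagents that add atoms: oxalyl chloride, O=C(Cl)C(=O)Cl (chlorine of 13 only; none of it remains in 14)
Why: Acid chloride formation under DMF catalysis and DMAP-catalysed acylation of the unhindered ring B phenol; the di-ortho-substituted B–C ester and the methyl ester should not exchange under these mild conditions.

Step 9
Reactants: 14 methyl 4-[(4-{[4-(benzyloxy)-2-methylbenzoyl]oxy}-2-methoxy-6-methylbenzoyl)oxy]-2-methylbenzoate
Product: 15 methyl 4-({4-[(4-hydroxy-2-methylbenzoyl)oxy]-2-methoxy-6-methylbenzoyl}oxy)-2-methylbenzoate
Conditions: H2 (1 atm), 10% Pd/C, EtOAc/THF, rt
Reagents that add atoms: none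
Why: Catalytic hydrogenolysis of the single benzyl ether; the three ester groups are inert and nothing else is reducible.

Step 10
Reactants: 15 methyl 4-({4-[(4-hydroxy-2-methylbenzoyl)oxy]-2-methoxy-6-methylbenzoyl}oxy)-2-methylbenzoate
Product: 18 methyl 4-({4-[(2,4-dihydroxy-6-methylbenzoyl)oxy]-2-methoxy-6-methylbenzoyl}oxy)-2-hydroxy-6-methylbenzoate, via ring A trifluoroacetate 16 (not isolated), via tris(trifluoroacetate) 17 (not isolated)
Conditions: TFA/TFAA (3:1), rt, 1 h; then [RuCl2(p-cymene)]2 (10 mol %), PhI(OCOCF3)2 (3 equiv), 80 °C; then H2O/THF, rt
Reagents that add atoms: phenyliodine bis(trifluoroacetate), O=C(O[I](OC(=O)C(F)(F)F)c1ccccc1)C(F)(F)F (oxygen of the two new C2 hydroxyls); trifluoroacetic anhydride, O=C(OC(=O)C(F)(F)F)C(F)(F)F (trifluoroacetyl groups of 16 and 17 only)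
Why: Proposed new method: in TFA the chloride-bridged dimer should give a cationic (p-cymene)Ru(OCOCF3) species of divalent ruthenium, which the methyl ester carbonyl of ring C and the aryl ester carbonyl of ring A each bind; carboxylate-assisted concerted metalation–deprotonation at the single free ortho C–H (C2) gives a five-membered ruthenacycle, PhI(OCOCF3)2 oxidises it to tetravalent ruthenium, and C–O reductive elimination releases the aryl trifluoroacetate and returns divalent ruthenium. The closest known reaction type is the ruthenium-catalysed ortho C–H oxygenation of simple alkyl benzoates in TFA/TFAA; its use twice in one molecule, with the aryl ester of a depside as one of the directors, is the untested part. No ring of the product is closed, since the metallacycles are transient, and no stereocenter is formed. Three selectivities are needed: C2 over C6 on rings A and C is fixed by the C6 methyl groups; ring B cannot be metalated through a five-membered chelate because both positions ortho to its carbonyl are substituted; and six-membered chelates reaching hydrogens on the aryloxy side should lose out through ring size, through the twist of the ring B carbonyl between OMe and methyl, and, on ring B, through the substituents flanking C3–H and C5–H. Stirring in TFA/TFAA beforehand converts the ring A phenol into 16, so no free phenol meets the oxidant, and each new oxygen is likewise formed as a trifluoroacetate in 17, which protects it from over-oxidation. Water then cleaves the three labile trifluoroacetates to 18 without touching the hindered depside esters.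

## Compound list

1 | 4-hydroxy-2-methylbenzoic acid | Cc1cc(O)ccc1C(=O)O | starting material
2 | methyl 4-hydroxy-2-methylbenzoate | COC(=O)c1c(C)cc(O)cc1 | intermediate
3 | methyl orsellinate (methyl 2,4-dihydroxy-6-methylbenzoate) | COC(=O)c1c(C)cc(O)cc1O | starting material
4 | benzyl bromide | BrCc1ccccc1 | starting material
5 | methyl 4-(benzyloxy)-2-hydroxy-6-methylbenzoate | COC(=O)c1c(C)cc(OCc2ccccc2)cc1O | intermediate
6 | methyl 4-(benzyloxy)-2-methoxy-6-methylbenzoate | COC(=O)c1c(C)cc(OCc2ccccc2)cc1OC | intermediate
7 | 4-(benzyloxy)-2-methoxy-6-methylbenzoic acid | COc1cc(OCc2ccccc2)cc(C)c1C(=O)O | intermediate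
8 | 4-(benzyloxy)-2-methoxy-6-methylbenzoic trifluoroacetic anhydride | COc1cc(OCc2ccccc2)cc(C)c1C(=O)OC(=O)C(F)(F)F | intermediate (not isolated)
9 | methyl 4-{[4-(benzyloxy)-2-methoxy-6-methylbenzoyl]oxy}-2-methylbenzoate | COC(=O)c1c(C)cc(OC(=O)c2c(C)cc(OCc3ccccc3)cc2OC)cc1 | intermediate
10 | methyl 4-[(4-hydroxy-2-methoxy-6-methylbenzoyl)oxy]-2-methylbenzoate | COC(=O)c1c(C)cc(OC(=O)c2c(C)cc(O)cc2OC)cc1 | intermediate
11 | benzyl 4-(benzyloxy)-2-methylbenzoate | Cc1cc(OCc2ccccc2)ccc1C(=O)OCc1ccccc1 | intermediate (not isolated)
12 | 4-(benzyloxy)-2-methylbenzoic acid | Cc1cc(OCc2ccccc2)ccc1C(=O)O | intermediate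
13 | 4-(benzyloxy)-2-methylbenzoyl chloride | Cc1cc(OCc2ccccc2)ccc1C(=O)Cl | intermediate (not isolated)
14 | methyl 4-[(4-{[4-(benzyloxy)-2-methylbenzoyl]oxy}-2-methoxy-6-methylbenzoyl)oxy]-2-methylbenzoate | COC(=O)c1c(C)cc(OC(=O)c2c(C)cc(OC(=O)c3c(C)cc(OCc4ccccc4)cc3)cc2OC)cc1 | intermediate
15 | methyl 4-({4-[(4-hydroxy-2-methylbenzoyl)oxy]-2-methoxy-6-methylbenzoyl}oxy)-2-methylbenzoate | COC(=O)c1c(C)cc(OC(=O)c2c(C)cc(OC(=O)c3c(C)cc(O)cc3)cc2OC)cc1 | intermediate
16 | methyl 4-{[2-methoxy-6-methyl-4-({2-methyl-4-[(trifluoroacetyl)oxy]benzoyl}oxy)benzoyl]oxy}-2-methylbenzoate | COC(=O)c1c(C)cc(OC(=O)c2c(C)cc(OC(=O)c3c(C)cc(OC(=O)C(F)(F)F)cc3)cc2OC)cc1 | intermediate (not isolated)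
17 | methyl 4-{[4-({2,4-bis[(trifluoroacetyl)oxy]-6-methylbenzoyl}oxy)-2-methoxy-6-methylbenzoyl]oxy}-2-methyl-6-[(trifluoroacetyl)oxy]benzoate | COC(=O)c1c(C)cc(OC(=O)c2c(C)cc(OC(=O)c3c(C)cc(OC(=O)C(F)(F)F)cc3OC(=O)C(F)(F)F)cc2OC)cc1OC(=O)C(F)(F)F | intermediate (not isolated)
18 | methyl 4-({4-[(2,4-dihydroxy-6-methylbenzoyl)oxy]-2-methoxy-6-methylbenzoyl}oxy)-2-hydroxy-6-methylbenzoate (CNP0563156.0) | COC(=O)c1c(C)cc(OC(=O)c2c(C)cc(OC(=O)c3c(C)cc(O)cc3O)cc2OC)cc1O | target

## Step count and least certain steps

Total: 10 steps. Longest linear sequence: 8 steps (3 → 5 → 6 → 7 → 9 → 10 → 14 → 15 → 18; steps 2, 3, 4, 5, 6, 8, 9 and 10). Compound 2 is also sold as such; buying it would remove step 1.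

Step 10 (key step, Proposed new method).
- What may go wrong: stalling after the first oxygenation, because the aryl ester carbonyl of ring A is a weaker donor than the methyl ester of ring C.
- Misdirected metalation through the ring B carbonyl at the unflanked C3–H of ring C, by way of a six-membered chelate.
- Acid-promoted scission of the di-ortho-substituted B–C ester through an acylium ion in hot TFA/TFAA.
- Oxidation of the methoxy-bearing ring B by the trivalent iodine reagent.
- Fallback, known chemistry only, setting out from 7 and 3 (with 4) and returning at 18:
  - Compound 7 is condensed under the conditions of step 5 with 3, whose chelated C2 hydroxyl should stay out of the reaction, to give methyl 4-{[4-(benzyloxy)-2-methoxy-6-methylbenzoyl]oxy}-2-hydroxy-6-methylbenzoate F1.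
  - Hydrogenolysis over 10% Pd/C frees the ring B phenol as methyl 2-hydroxy-4-[(4-hydroxy-2-methoxy-6-methylbenzoyl)oxy]-6-methylbenzoate F2.
  - Separately 3 is benzylated on both oxygens with excess 4 (K2CO3, DMF, heat) to methyl 2,4-bis(benzyloxy)-6-methylbenzoate F3 and saponified (KOH, aqueous DMSO) to 2,4-bis(benzyloxy)-6-methylbenzoic acid F4.
  - TFAA-mediated esterification of F4 with the unchelated ring B hydroxyl of F2 gives methyl 4-[(4-{[2,4-bis(benzyloxy)-6-methylbenzoyl]oxy}-2-methoxy-6-methylbenzoyl)oxy]-2-hydroxy-6-methylbenzoate F5, and hydrogenolysis of both benzyl ethers gives 18.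
  - The price is that both C2/C4 pairs must be handled through chelation and the A–B ester must be made on a di-ortho-substituted acid.

Step 5 (B–C esterification).
- What may go wrong: trifluoroacetylation of the electron-poor phenol could outpace aroyl transfer, capture of the acylium ion could be slow, and the benzyl ether could be eroded by acid over a long reaction time.
- Fallback, setting out from 7 and returning at 9, forms the aryl–oxygen bond instead of the acyl–oxygen bond:
  - Purchased methyl 4-iodo-2-methylbenzoate F6 is oxidised with mCPBA in the presence of TsOH·H2O and anisole to [4-(methoxycarbonyl)-3-methylphenyl](4-methoxyphenyl)iodonium 4-methylbenzenesulfonate F7.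
  - The potassium salt of 7 (t-BuOK, toluene, heat) is O-arylated by F7, the electron-poor aryl group being the one transferred, to give 9.
  - This metal-free arylation of carboxylates is known to tolerate hindered acids.

Step 4 (hydrolysis of the hindered ester).
- What may go wrong: incomplete attack of hydroxide at the shielded carbonyl, and decarboxylation of the electron-rich acid during acidification.
- Fallback, setting out from 6 and returning at 7: the ester is cleaved at its methyl carbon instead, by SN2 attack of iodide (LiI, pyridine, reflux; then cold dilute acid). This avoids the carbonyl altogether, and no new compound is formed on this path (entry F0).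

Step 2 (selective benzylation).
- What may go wrong: over-alkylation at the chelated C2 oxygen, or incomplete conversion if the halide is kept short.
- Fallback, setting out from 3 and 4 and returning at 5: exhaustive benzylation (excess 4, K2CO3, DMF, heat) gives methyl 2,4-bis(benzyloxy)-6-methylbenzoate F8, identical in structure with F3. Chelation-controlled removal of only the benzyl group ortho to the ester with MgBr2·OEt2 (toluene/ether, warm) gives 5.

## Further compounds

F1 | step 10 | methyl 4-{[4-(benzyloxy)-2-methoxy-6-methylbenzoyl]oxy}-2-hydroxy-6-methylbenzoate | COC(=O)c1c(C)cc(OC(=O)c2c(C)cc(OCc3ccccc3)cc2OC)cc1O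
F2 | step 10 | methyl 2-hydroxy-4-[(4-hydroxy-2-methoxy-6-methylbenzoyl)oxy]-6-methylbenzoate | COC(=O)c1c(C)cc(OC(=O)c2c(C)cc(O)cc2OC)cc1O
F3 | step 10 | methyl 2,4-bis(benzyloxy)-6-methylbenzoate | COC(=O)c1c(C)cc(OCc2ccccc2)cc1OCc1ccccc1
F4 | step 10 | 2,4-bis(benzyloxy)-6-methylbenzoic acid | OC(=O)c1c(C)cc(OCc2ccccc2)cc1OCc1ccccc1
F5 | step 10 | methyl 4-[(4-{[2,4-bis(benzyloxy)-6-methylbenzoyl]oxy}-2-methoxy-6-methylbenzoyl)oxy]-2-hydroxy-6-methylbenzoate | COC(=O)c1c(C)cc(OC(=O)c2c(C)cc(OC(=O)c3c(C)cc(OCc4ccccc4)cc3OCc5ccccc5)cc2OC)cc1O
F6 | step 5 | methyl 4-iodo-2-methylbenzoate | COC(=O)c1ccc(I)cc1C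
F7 | step 5 | [4-(methoxycarbonyl)-3-methylphenyl](4-methoxyphenyl)iodonium 4-methylbenzenesulfonate | COC(=O)c1ccc([I+]c2ccc(OC)cc2)cc1C.Cc1ccc(S(=O)(=O)[O-])cc1
F0 | step 4 | none | none
F8 | step 2 | methyl 2,4-bis(benzyloxy)-6-methylbenzoate | COC(=O)c1c(C)cc(OCc2ccccc2)cc1OCc1ccccc1
A1 | alternative 1 | methyl acetoacetate | COC(=O)CC(C)=O
A2 | alternative 1 | methyl (E)-but-2-enoate | C/C=C/C(=O)OC
A3 | alternative 1 | methyl trans-2-methyl-4,6-dioxocyclohexane-1-carboxylate (racemic, one enantiomer drawn) | COC(=O)[C@H]1[C@H](C)CC(=O)CC1=O
A4 | alternative 1 | methyl trans-4-{[4-(benzyloxy)-2-methoxy-6-methylbenzoyl]oxy}-6-methyl-2-oxocyclohex-3-ene-1-carboxylate (racemic, one enantiomer drawn) | COC(=O)[C@H]1[C@H](C)CC(OC(=O)c2c(C)cc(OCc3ccccc3)cc2OC)=CC1=O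
A5 | alternative 2 | 2-iodo-3-methoxy-5-(triisopropylsilyloxy)phenyl trifluoromethanesulfonate | COc1cc(O[Si](C(C)C)(C(C)C)C(C)C)cc(OS(=O)(=O)C(F)(F)F)c1I
A6 | alternative 2 | 1,1-dimethoxyethene | C=C(OC)OC
A7 | alternative 2 | 2,8,8-trimethoxy-4-(triisopropylsilyloxy)bicyclo[4.2.0]octa-1,3,5-triene (ring B benzocyclobutenone dimethyl acetal) | COc1cc(O[Si](C(C)C)(C(C)C)C(C)C)cc2c1C(OC)(OC)C2
A8 | alternative 2 | 5-methoxy-3-(triisopropylsilyloxy)bicyclo[4.2.0]octa-1,3,5-trien-7-one | COc1cc(O[Si](C(C)C)(C(C)C)C(C)C)cc2c1C(=O)C2
A9 | alternative 3 | 3-(benzyloxy)-4-(methoxycarbonyl)-5-methylphenyl 4-methoxy-6-methyl-2-oxo-2H-pyran-5-carboxylate | COc1cc(=O)oc(C)c1C(=O)Oc1cc(C)c(C(=O)OC)c(OCc2ccccc2)c1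
A10 | alternative 3 | 1,1-bis(trimethylsilyloxy)ethene | C=C(O[Si](C)(C)C)O[Si](C)(C)C
A11 | alternative 3 | methyl 2-(benzyloxy)-4-[(4-hydroxy-2-methoxy-6-methylbenzoyl)oxy]-6-methylbenzoate | COC(=O)c1c(C)cc(OC(=O)c2c(C)cc(O)cc2OC)cc1OCc1ccccc1
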